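For the ochre flask the choice is to follow one number, the ratio of isomer of the product to target, and to follow it in powers of ten. All yields count as fractions of the substrate charged.

| flask | substrate | partner | free catalyst | remark | time |
|---|---|---|---|---|---|
| ochre | 0.055 M | 0.066 M | 0.41 mM | the very flask that is asked about, followed so far |  |
| grey | 0.11 M | 0.066 M | 0.41 mM | run made earlier |  |
| flask | 0.055 M | 0.0660 M | 0.41 mM |  | 20 h |

ochre run (percent of the substrate charged)

| time / min | isomer of the product / % | target / % |
|---|---|---|
| 15.0 | 0 | 0.6 |
| 30.0 | 0.7 | 2.2 |
| 40.0 | 0.7 | 4.2 |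
| 60.0 | 1.1 | 4.9 |
| 80.0 | 2.1 | 6.1 |
| 90.0 | 2.3 | 8.0 |

grey run (percent of the substrate charged)

| time / h | isomer of the product / % | target / % |
|---|---|---|
| 3.00 | 3.5 | 11.1 |
| 6.00 | 6.8 | 15.3 |
| 8.00 | 9.2 | 16.3 |
| 12.0 | 13.6 | 16.6 |
| 15.0 | 15.2 | 15.4 |
| 20.0 | 18.8 | 13.9 |

(readings scatter by 0.5 percentage points)

1. ratio of isomer of the product to target at 15 min
2. ratio of isomer of the product to target at 2.5 h
3. ratio of isomer of the product to target at 20 h
4. which of isomer of the product and target there is more of at 20 h

The grey run looks contradictory. At 3.00 h its ratio reads 0.315, which suggests a side channel with a constant share of the flow, yet at 20.0 h it reads 1.35, with more isomer of the product than target. A constant share keeps the ratio constant, so the ratio in grey is no share but a moving quantity, and its motion can be reckoned. Between those readings the grey ratio gains 0.632 of a power of ten. That gives the climb, the powers of ten gained by the ratio per unit time, as 0.0372 h⁻¹. The gain per hour is uneven across the grey readings, so this average is a rough one.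

The ochre ratio reads 0.287 at 90.0 min. Carried at that climb over the remaining 18.5 h, it gains 0.688 of a power of ten, so the reckoning here gives 1.40 at 20 h.

The forecast gives 0.23 at 15 min, 0.31 at 2.5 h and 1.25 at 20 h, with isomer of the product ahead, holding that “ratios should follow time, not concentration”. Its last figure stands below the reckoning here.

The ochre flask gives ratios of 0.198, 0.288 and 1.24 at those times, with isomer of the product ahead, 23.2% against 18.7% of target. The early ratio of the forecast stands above the flask's, and the reckoning here overshoots the last one.

    substrate + partner → uncatalysed product (k = 0.0170 L mol⁻¹ h⁻¹)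
    substrate + partner ⇌ target (K = 9.20 L mol⁻¹, k = 0.900 L mol⁻¹ h⁻¹)
    free catalyst → spent catalyst (k = 0.00790 h⁻¹)
    substrate + partner ⇌ isomer of the product (K = 36.0 L mol⁻¹, k = 0.170 L mol⁻¹ h⁻¹)
    target + free catalyst ⇌ isomer of the product + free catalyst, rate k5*[free catalyst]*[target] forward; the back reaction follows from the equilibrium constant (k = 120 L mol⁻¹ h⁻¹)
    target → over-reaction product (k = 6.00 × 10⁻⁵ h⁻¹)

Between 2.5 h and 20 h the ochre flask climbs 0.0362 h⁻¹, against 0.0372 h⁻¹ read from grey. Part of that climb comes from the catalysed turning of target, the kinetic product, into isomer of the product: without that step the ochre ratio at 20 h ends at 0.461 instead of 1.24. The largest single effect on the early ochre ratio is the direct turning of substrate + partner into isomer of the product: without it the ratio at 15 min stands at 0.00620 instead of 0.198. A neighbouring flask, the same recipe with 0.160 mM of free catalyst, less than 0.41 mM, climbs 0.0288 h⁻¹ over the same span and ends at a ratio of 0.772.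

The earlier runs and the new flask come from a simulation on assumed constants; the scatter is artificial.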